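**Strategy.** The para-substituted phenol ring is built, not bought. The benzene ring (C1 carries the CH2CH2O arm, C4 the oxygen) is disconnected at C3–C4 and C5–C6. Ring atoms C1, C2, C3 and C6 derive from C5, C4, C3 and C6 of a 5-substituted 2-pyrone; C4 and C5 derive from 1,1-dimethoxyethene, whose acetal carbon brings the phenolic oxygen. One thermal operation performs the [4+2] cycloaddition, expels CO2 and methanol, and delivers the anisole. The precursor is the complete C37 ester of 5-(2-hydroxyethyl)-2-pyrone, assembled by B-alkyl Suzuki coupling on 5-bromo-2-pyrone and carbodiimide esterification, so that only O-demethylation remains afterwards.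

Key step: step 6

Remark on the chemistry: the target has no stereocentre, and its acyl chain is taken as the unbranched C37 acid (C22 + C15). Adduct 13 forms as a racemate whose two bridgehead centres vanish on aromatisation.

**Step 1**
Reactants: 1 coumalic acid
Product: 2 5-bromo-2H-pyran-2-one
Conditions: NBS (1.05 equiv), LiOAc (0.2 equiv), MeCN–H2O (9:1), rt
Reagents that add atoms: N-bromosuccinimide, O=C1CCC(=O)N1Br
Why: Hunsdiecker-type bromodecarboxylation of a vinylogous (α,β-unsaturated) carboxylic acid, in which the carboxylate-bearing C5 is brominated ipso and CO2 is lost; one equivalent of NBS should keep C3 unbrominated.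

**Step 2**
Reactants: 2 5-bromo-2H-pyran-2-one; 3 tert-butyldimethyl(vinyloxy)silane
Product: 5 5-[2-(tert-butyldimethylsilyloxy)ethyl]-2H-pyran-2-one, via alkyl-9-BBN borane 4 (not isolated)
Conditions: 3 (1.5 equiv), 9-BBN (1.4 equiv), THF, 0 °C → rt; then 2, PdCl2(dppf) (5 mol%), aq. K3PO4 (3 equiv), DMF, rt
Reagents that add atoms: none
Why: Anti-Markovnikov hydroboration of the enol ether puts boron on the terminal carbon, and the primary alkylborane then undergoes B-alkyl Suzuki–Miyaura coupling at the vinylic C5–Br bond; phosphate base at room temperature and a slight deficit of 9-BBN relative to 3 are chosen to spare the base- and hydride-sensitive pyrone.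

**Step 3**
Reactants: 5 5-[2-(tert-butyldimethylsilyloxy)ethyl]-2H-pyran-2-one
Product: 6 5-(2-hydroxyethyl)-2H-pyran-2-one
Conditions: camphorsulfonic acid (10 mol%), MeOH, 0 °C → rt; evaporate
Reagents that add atoms: none
Why: Acid-catalysed methanolysis of a primary silyl ether (protecting-group removal); the 2-pyrone tolerates acid, whereas basic fluoride is avoided, and evaporation spares an aqueous extraction of the polar alcohol.

**Step 4**
Reactants: 7 1-bromodocosane; 8 15-bromopentadecanoic acid
Product: 10 heptatriacontanoic acid, via docosylmagnesium bromide 9 (not isolated)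
Conditions: 7, Mg, THF, 45 °C; separately 8, MeMgCl (1.0 equiv), THF, −20 °C; then Li2CuCl4 (3 mol%), add 9 (1.4 equiv), −10 °C → rt; aq. HCl
Reagents that add atoms: none
Why: Copper-catalysed sp3–sp3 cross-coupling (Kochi-type) of a primary alkyl Grignard reagent with a primary alkyl bromide, the acid being masked in the flask as its chloromagnesium carboxylate so that it does not quench the Grignard reagent.

**Step 5**
Reactants: 6 5-(2-hydroxyethyl)-2H-pyran-2-one; 10 heptatriacontanoic acid
Product: 11 2-(2-oxo-2H-pyran-5-yl)ethyl heptatriacontanoate
Conditions: N,N'-diisopropylcarbodiimide (1.3 equiv), DMAP (0.2 equiv), CH2Cl2–toluene, 40 °C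
Reagents that add atoms: none
Why: Steglich esterification, in which DMAP intercepts the O-acylisourea and the acylpyridinium acylates the primary alcohol under near-neutral conditions that leave the pyrone untouched; gentle warming keeps the wax acid in solution.

**Step 6**
Reactants: 11 2-(2-oxo-2H-pyran-5-yl)ethyl heptatriacontanoate; 12 1,1-dimethoxyethene
Product: 15 2-(4-methoxyphenyl)ethyl heptatriacontanoate, via bridged lactone cycloadduct 13 (not isolated), via dimethoxycyclohexadiene ester 14 (not isolated)
Conditions: 12 (10 equiv), K2CO3 (trace), toluene, sealed tube, 150 °C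
Reagents that add atoms: none
Why: The electron-rich alkene adds across C3 and C6 of the electron-poor pyrone diene in a concerted but asynchronous [4+2] cycloaddition (C6–CH2 bonding in the lead) to give the 2-oxabicyclo[2.2.2]octenone 13, which loses CO2 by retro-[4+2] to the 4,4-dimethoxycyclohexadiene 14 and then methanol by thermal 1,2-elimination. The closest known reaction type is the Diels–Alder/decarboxylation/aromatisation sequence of 2-pyrones with ketene acetals, which turns pyrones into anisoles. The one new ring, the six-membered carbocycle, is closed by intermolecular cycloaddition that forms both new C–C bonds (pyrone C6 to the methylene carbon, pyrone C3 to the acetal carbon), not by a stepwise cyclisation. No stereocentre is set, because the two bridgehead centres of racemic 13 are erased on aromatisation. The step needs regioselectivity only, and matched polarisation secures it: C6, the diene terminus bound to the ring oxygen, is the electrophilic end and the unsubstituted CH2 of the acetal is its nucleophilic carbon, so the oxygen-bearing carbon lands on C3, para to the C5 side chain. The saturated ester is a thermal spectator, and the trace of base together with excess acetal guards against acid-induced loss of the dienophile.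

**Step 7**
Reactants: 15 2-(4-methoxyphenyl)ethyl heptatriacontanoate
Product: 16 2-(4-hydroxyphenyl)ethyl heptatriacontanoate (target)
Conditions: BBr3 (2 equiv), CH2Cl2, −40 → 0 °C; then H2O
Reagents that add atoms: none
Why: Lewis-acid aryl methyl ether cleavage, in which BBr3 coordinates the anisole oxygen and bromide removes the methyl group by SN2; at or below 0 °C this should be much faster than cleavage of a primary alkyl carboxylate.

**Compound list**
1 | coumalic acid (2-oxo-2H-pyran-5-carboxylic acid) | OC(=O)c1ccc(=O)oc1 | starting material
2 | 5-bromo-2H-pyran-2-one | Brc1ccc(=O)oc1 | intermediate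
3 | tert-butyldimethyl(vinyloxy)silane | C=CO[Si](C)(C)C(C)(C)C | starting material
4 | 9-[2-(tert-butyldimethylsilyloxy)ethyl]-9-borabicyclo[3.3.1]nonane | CC(C)(C)[Si](C)(C)OCCB1C2CCCC1CCC2 | intermediate (not isolated)
5 | 5-[2-(tert-butyldimethylsilyloxy)ethyl]-2H-pyran-2-one | CC(C)(C)[Si](C)(C)OCCc1ccc(=O)oc1 | intermediate
6 | 5-(2-hydroxyethyl)-2H-pyran-2-one | OCCc1ccc(=O)oc1 | intermediate
7 | 1-bromodocosane | CCCCCCCCCCCCCCCCCCCCCCBr | starting material
8 | 15-bromopentadecanoic acid | BrCCCCCCCCCCCCCCC(=O)O | starting material
9 | docosylmagnesium bromide | CCCCCCCCCCCCCCCCCCCCCC[Mg]Br | intermediate (not isolated)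
10 | heptatriacontanoic acid | CCCCCCCCCCCCCCCCCCCCCCCCCCCCCCCCCCCCC(=O)O | intermediate
11 | 2-(2-oxo-2H-pyran-5-yl)ethyl heptatriacontanoate | CCCCCCCCCCCCCCCCCCCCCCCCCCCCCCCCCCCCC(=O)OCCc1ccc(=O)oc1 | intermediate
12 | 1,1-dimethoxyethene | C=C(OC)OC | starting material
13 | 2-(8,8-dimethoxy-3-oxo-2-oxabicyclo[2.2.2]oct-5-en-6-yl)ethyl heptatriacontanoate (racemic) | CCCCCCCCCCCCCCCCCCCCCCCCCCCCCCCCCCCCC(=O)OCCC1=CC2C(=O)OC1CC2(OC)OC | intermediate (not isolated)
14 | 2-(4,4-dimethoxycyclohexa-1,5-dien-1-yl)ethyl heptatriacontanoate | CCCCCCCCCCCCCCCCCCCCCCCCCCCCCCCCCCCCC(=O)OCCC1=CCC(OC)(OC)C=C1 | intermediate (not isolated)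
15 | 2-(4-methoxyphenyl)ethyl heptatriacontanoate | CCCCCCCCCCCCCCCCCCCCCCCCCCCCCCCCCCCCC(=O)OCCc1ccc(OC)cc1 | intermediate
16 | 2-(4-hydroxyphenyl)ethyl heptatriacontanoate | CCCCCCCCCCCCCCCCCCCCCCCCCCCCCCCCCCCCC(=O)OCCc1ccc(O)cc1 | target

**Total step count:** 7
**Longest linear sequence:** 6 steps (steps 1, 2, 3, 5, 6, 7, from coumalic acid); the acid branch (step 4) joins at step 5.

**Steps most likely to fail**

Step 6. The unactivated 5-alkylpyrone may cycloadd more slowly than the ketene acetal oligomerises or is lost to adventitious acid and moisture, so that conversion stalls. Some addition in the reverse orientation would also divert material to the meta isomer. Fallback: the anisole ring is taken ready-made. Setting out from acid 10, Steglich esterification (N,N'-diisopropylcarbodiimide, DMAP, CH2Cl2–toluene, 40 °C) with purchased 2-(4-methoxyphenyl)ethanol F1 should give the same ester, and the route is rejoined at 15.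

Step 2. The β-silyloxyethylborane may undergo β-elimination or protodeboronation before transmetalation, and aqueous base may open the pyrone lactone. Fallback: a base-free enolate coupling followed by adjustment of the oxidation state. Setting out from 2, palladium-catalysed coupling with the Reformatsky reagent BrZnCH2CO2t-Bu (Pd[P(t-Bu)3]2 cat., THF, rt) should give tert-butyl 2-(2-oxo-2H-pyran-5-yl)acetate F2. Trifluoroacetic acid in CH2Cl2 then frees 2-(2-oxo-2H-pyran-5-yl)acetic acid F3. BH3·SMe2 (THF, 0 °C) should reduce the free acid faster than it touches the conjugated lactone, and the route is rejoined at 6.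

Step 7. BBr3 may also cleave the alkyl ester C–O bond, and the wax ester may dissolve too poorly at low temperature for demethylation to finish before that happens. Fallback: the ester is taken apart on purpose and rebuilt on the free phenol. Setting out from 15, saponification (KOH, EtOH–toluene, reflux; acidify) returns acid 10 and releases 2-(4-methoxyphenyl)ethanol F1, the alcohol already named under step 6. Thiolate demethylation (NaSEt, DMF, 130 °C) should convert it into 4-(2-hydroxyethyl)phenol F4. Mitsunobu esterification of F4 with 10 (PPh3, diisopropyl azodicarboxylate, THF–toluene), which activates only the aliphatic hydroxyl, should then give the target, and the route is rejoined at 16.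

**Further compounds**
F1 | step 6 | 2-(4-methoxyphenyl)ethanol | COc1ccc(CCO)cc1
F2 | step 2 | tert-butyl 2-(2-oxo-2H-pyran-5-yl)acetate | CC(C)(C)OC(=O)Cc1ccc(=O)oc1
F3 | step 2 | 2-(2-oxo-2H-pyran-5-yl)acetic acid | OC(=O)Cc1ccc(=O)oc1
F4 | step 7 | 4-(2-hydroxyethyl)phenol | OCCc1ccc(O)cc1
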